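Everything rests on cutting the five-membered oxygen ring of the naphtho[1,8-bc]furan twice: between the ether oxygen and naphthalene C8 and between the spiro carbon and naphthalene C1 (numbering of 6-methyl-2-naphthol). In one operation a 1-naphthyl Grignard reagent adds to the imide carbonyl beside the methoxy group, and the hemiaminal oxygen so formed then replaces the peri C8–H bond under Pd catalysis with a chiral amino acid ligand. The step exploits the peri relationship of C1 and C8 around the spiro N,O-ketal carbon and the stereolability of the hemiaminal, which allows a dynamic kinetic resolution. The precursors are silylated 1-bromo-6-methyl-2-naphthol and N-(2-silyloxyethyl)-3-methoxyphthalimide.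

Key step: step 4

Assumptions: 1, 2 and 4 are taken as catalogue compounds; the Grignard reagent is taken to add to the imide carbonyl next to the methoxy group (magnesium chelation), which is to be confirmed on 9.

Step 1
Reactants: 1 3-methoxyphthalic anhydride; 2 2-[(tert-butyldimethylsilyl)oxy]ethan-1-amine
Product: 3 2-{2-[(tert-butyldimethylsilyl)oxy]ethyl}-4-methoxyisoindoline-1,3-dione
Conditions: toluene, Et3N (10 mol %), reflux, Dean–Stark trap
Reagents that add atoms: none
Why: Imide formation from a cyclic anhydride and a primary amine (ring opening to the amic acid, then thermal cyclodehydration); both amic acid regioisomers converge on the same imide and the silyl ether should survive the neutral conditions.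

Step 2
Reactants: 4 6-methylnaphthalen-2-ol
Product: 5 1-bromo-6-methylnaphthalen-2-ol
Conditions: NBS (1.05 equiv), MeCN, 0 °C, dark
Reagents that add atoms: N-bromosuccinimide, O=C1CCC(=O)N1Br
Why: Electrophilic aromatic bromination of a 2-naphthol, which should occur at C1, the alpha position ortho to the hydroxyl group.

Step 3
Reactants: 5 1-bromo-6-methylnaphthalen-2-ol
Product: 6 [(1-bromo-6-methylnaphthalen-2-yl)oxy](tert-butyl)dimethylsilane
Conditions: TBSCl, imidazole, DMF, rt
Reagents that add atoms: tert-butyldimethylsilyl chloride, CC(C)(C)[Si](C)(C)Cl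
Why: Silylation of the phenol (imidazole-promoted silyl ether formation) removes the acidic proton before Grignard formation and shields the naphthol from PhI(OAc)2 in the next step.

Step 4
Reactants: 6 [(1-bromo-6-methylnaphthalen-2-yl)oxy](tert-butyl)dimethylsilane; 3 2-{2-[(tert-butyldimethylsilyl)oxy]ethyl}-4-methoxyisoindoline-1,3-dione
Product: 9 (R)-3'-[(tert-butyldimethylsilyl)oxy]-2-{2-[(tert-butyldimethylsilyl)oxy]ethyl}-7-methoxy-7'-methyl-2'H-spiro[isoindoline-1,2'-naphtho[1,8-bc]furan]-3-one (the bis-silyl ether of the target with the target's spatial arrangement at the spiro carbon), via arylmagnesium bromide 7 (not isolated), via hydroxylactam 8 (not isolated)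
Conditions: one pot: 6, Mg, THF, 60 °C; 3, toluene, −20 °C to rt; AcOH (1 equiv), solvent exchange to C6F6; Pd(OAc)2 (10 mol %), N-Boc-tert-leucine (20 mol %, enantiomer giving 9), PhI(OAc)2 (1.5 equiv), Li2CO3 (1.5 equiv), 80 °C
Reagents that add atoms: none
Why: Proposed new method: Grignard reagent 7 adds once to the imide carbonyl next to the methoxy group (Mg chelated between OMe and that carbonyl oxygen) to give hydroxylactam 8, whose enantiomers interconvert through the ring-opened 2-aroylbenzamide and the N-acyliminium ion; its alkoxide binds divalent palladium, the amino acid ligand assists concerted metalation–deprotonation of the peri C8–H bond to a six-membered oxapalladacycle, PhI(OAc)2 oxidises this to tetravalent palladium and C(aryl)–O reductive elimination releases 9. The closest known reaction types are the mono-addition of Grignard reagents to N-alkylphthalimides, the hydroxyl-directed C–H activation/C–O cyclisation of tertiary alcohols with Pd(OAc)2 and PhI(OAc)2, and the enantioselective C–H activation/C–O cyclisation of diarylacetic acids with Pd(OAc)2 and mono-N-protected amino acids; new are the peri C–H bond and the use as a dynamic kinetic resolution of a racemising hemiaminal. One ring is closed, the five-membered oxygen ring of the naphtho[1,8-bc]furan, by reductive elimination from the six-membered palladacycle (peri annulation, oxygen and carbon both already held on the metal). The spiro carbon is the only new stereocentre and is fixed in the C–H palladation, where the chiral ligand selects the enantiomer of 8 whose lactam nitrogen and aryl carbon, lying above and below the palladacycle, fit its tert-butyl group; the sense of induction cannot be predicted with confidence and must be confirmed, so the ligand enantiomer is chosen by trial. The step needs carbonyl regioselectivity (chelation), C–H site selectivity (the ortho positions flanking the carbinol carry OTBS and OMe, so only the peri C–H can be reached) and racemisation of 8 faster than cyclisation of its mismatched enantiomer (acetate and carbonate at 80 °C).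

Step 5
Reactants: 9 (R)-3'-[(tert-butyldimethylsilyl)oxy]-2-{2-[(tert-butyldimethylsilyl)oxy]ethyl}-7-methoxy-7'-methyl-2'H-spiro[isoindoline-1,2'-naphtho[1,8-bc]furan]-3-one
Product: 10 (S)-3'-hydroxy-2-(2-hydroxyethyl)-7-methoxy-7'-methyl-2'H-spiro[isoindoline-1,2'-naphtho[1,8-bc]furan]-3-one (CNP0434366.2)
Conditions: TBAF (2.5 equiv), AcOH (2.5 equiv), THF, 0 °C to rt
Reagents that add atoms: none
Why: Fluoride-mediated cleavage of both silyl ethers, buffered with acetic acid so that no free naphtholate opens the N,O-ketal through an ortho-quinone methide; no bond at the stereocentre is touched, and the descriptor changes from R to S only because the CIP ranking of the two aryl groups is reversed when O–Si becomes O–H.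

Compound list
1 | 3-methoxyphthalic anhydride (4-methoxy-2-benzofuran-1,3-dione) | COc1cccc2c1C(=O)OC2=O | starting material
2 | 2-[(tert-butyldimethylsilyl)oxy]ethan-1-amine | NCCO[Si](C)(C)C(C)(C)C | starting material
3 | 2-{2-[(tert-butyldimethylsilyl)oxy]ethyl}-4-methoxyisoindoline-1,3-dione | COc1cccc2c1C(=O)N(CCO[Si](C)(C)C(C)(C)C)C2=O | intermediate
4 | 6-methylnaphthalen-2-ol | Cc1ccc2cc(O)ccc2c1 | starting material
5 | 1-bromo-6-methylnaphthalen-2-ol | Cc1ccc2c(Br)c(O)ccc2c1 | intermediate
6 | [(1-bromo-6-methylnaphthalen-2-yl)oxy](tert-butyl)dimethylsilane | Cc1ccc2c(Br)c(O[Si](C)(C)C(C)(C)C)ccc2c1 | intermediate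
7 | {2-[(tert-butyldimethylsilyl)oxy]-6-methylnaphthalen-1-yl}magnesium bromide | Cc1ccc2c([Mg]Br)c(O[Si](C)(C)C(C)(C)C)ccc2c1 | intermediate
8 | racemic, stereolabile 2-{2-[(tert-butyldimethylsilyl)oxy]ethyl}-3-{2-[(tert-butyldimethylsilyl)oxy]-6-methylnaphthalen-1-yl}-3-hydroxy-4-methoxyisoindolin-1-one | COc1cccc2c1C(O)(c1c(O[Si](C)(C)C(C)(C)C)ccc3cc(C)ccc13)N(CCO[Si](C)(C)C(C)(C)C)C2=O | intermediate
9 | (R)-3'-[(tert-butyldimethylsilyl)oxy]-2-{2-[(tert-butyldimethylsilyl)oxy]ethyl}-7-methoxy-7'-methyl-2'H-spiro[isoindoline-1,2'-naphtho[1,8-bc]furan]-3-one | COc1cccc2c1[C@]1(Oc3cc(C)cc4ccc(O[Si](C)(C)C(C)(C)C)c1c34)N(CCO[Si](C)(C)C(C)(C)C)C2=O | intermediate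
10 | (S)-3'-hydroxy-2-(2-hydroxyethyl)-7-methoxy-7'-methyl-2'H-spiro[isoindoline-1,2'-naphtho[1,8-bc]furan]-3-one | COc1cccc2c1[C@]1(Oc3cc(C)cc4ccc(O)c1c34)N(CCO)C2=O | target

Total step count: 5. Longest linear sequence: 4 steps (steps 2, 3, 4 and 5).

Steps most likely to fail

Step 4 (Proposed new method). The ligand-bound palladium may not discriminate well enough between the two interconverting hemiaminal enantiomers, or ligand-free background palladation may erode the selectivity, so that the ring closure proceeds with low enantiomeric purity. The fallback sets out from 6 and 3. The same one-pot Grignard addition through 7 and 8 is closed without a chiral ligand (Pd(OAc)2 10 mol %, PhI(OAc)2, Li2CO3, C6F6, 100 °C), the known hydroxyl-directed C–H activation/C–O cyclisation of tertiary alcohols. This should give the racemic spiro bis-silyl ether F1. Preparative supercritical-fluid chromatography on a chiral stationary phase (amylose tris(3,5-dimethylphenylcarbamate)) then separates the enantiomers and returns to the route at 9. The unwanted enantiomer should be racemisable with a catalytic sulfonic acid through the N-acyliminium ion and can be recycled.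

Step 5. Fluoride may generate the free naphtholate faster than it is protonated; reversible opening of the spiro N,O-ketal through an ortho-quinone methide would then erode the enantiomeric purity. The fallback sets out from 5 and avoids any naphtholate after the stereocentre is set:
- Benzylation (BnBr, K2CO3, acetone, reflux) gives 2-(benzyloxy)-1-bromo-6-methylnaphthalene F2.
- The one-pot sequence of step 4 with 3 then runs through the arylmagnesium bromide F3 and the hydroxylactam F4 to the benzyl-protected spiro compound F5.
- TBAF in THF removes the primary silyl ether while the naphthol stays masked and gives the alcohol F6.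
- Hydrogenolysis (H2, 10% Pd/C, EtOAc, rt) cleaves the aryl benzyl ether under neutral conditions and comes back to the route at 10.

Step 1. Cyclodehydration may stall at the amic acid, or the carboxylic acid intermediate may cleave the silyl ether at reflux. The fallback sets out from 1: condensation with 2-aminoethanol (toluene, reflux, Dean–Stark trap) gives 2-(2-hydroxyethyl)-4-methoxyisoindoline-1,3-dione F7, and silylation (TBSCl, imidazole, DMF, rt) returns to the route at 3.

Further compounds
F1 | step 4 | racemic 3'-[(tert-butyldimethylsilyl)oxy]-2-{2-[(tert-butyldimethylsilyl)oxy]ethyl}-7-methoxy-7'-methyl-2'H-spiro[isoindoline-1,2'-naphtho[1,8-bc]furan]-3-one | COc1cccc2c1C1(Oc3cc(C)cc4ccc(O[Si](C)(C)C(C)(C)C)c1c34)N(CCO[Si](C)(C)C(C)(C)C)C2=O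
F2 | step 5 | 2-(benzyloxy)-1-bromo-6-methylnaphthalene | Cc1ccc2c(Br)c(OCc3ccccc3)ccc2c1
F3 | step 5 | [2-(benzyloxy)-6-methylnaphthalen-1-yl]magnesium bromide | Cc1ccc2c([Mg]Br)c(OCc3ccccc3)ccc2c1
F4 | step 5 | racemic, stereolabile 3-[2-(benzyloxy)-6-methylnaphthalen-1-yl]-2-{2-[(tert-butyldimethylsilyl)oxy]ethyl}-3-hydroxy-4-methoxyisoindolin-1-one | COc1cccc2c1C(O)(c1c(OCc5ccccc5)ccc3cc(C)ccc13)N(CCO[Si](C)(C)C(C)(C)C)C2=O
F5 | step 5 | (S)-3'-(benzyloxy)-2-{2-[(tert-butyldimethylsilyl)oxy]ethyl}-7-methoxy-7'-methyl-2'H-spiro[isoindoline-1,2'-naphtho[1,8-bc]furan]-3-one | COc1cccc2c1[C@]1(Oc3cc(C)cc4ccc(OCc5ccccc5)c1c34)N(CCO[Si](C)(C)C(C)(C)C)C2=O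
F6 | step 5 | (S)-3'-(benzyloxy)-2-(2-hydroxyethyl)-7-methoxy-7'-methyl-2'H-spiro[isoindoline-1,2'-naphtho[1,8-bc]furan]-3-one | COc1cccc2c1[C@]1(Oc3cc(C)cc4ccc(OCc5ccccc5)c1c34)N(CCO)C2=O
F7 | step 1 | 2-(2-hydroxyethyl)-4-methoxyisoindoline-1,3-dione | COc1cccc2c1C(=O)N(CCO)C2=O
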